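**Retrosynthetic overview**
- **Numbering and feature.** The upper flavan has rings A (benzo), B (2-aryl) and C (pyran), with unprimed atoms; the lower epiafzelechin has rings D, E and F, with primed atoms. The plan rests on ring C. Its O1–C2–C3–C4 chain carries only ring B on C2 and ring D (through C6') on C4, these two are 1,3-cis, and C3 has no substituent that could steer a cationic coupling.
- **Disconnection.** Ring C is cut at C4–C6', C3–C4 and O1–C2 at once. This gives a ring A salicylaldehyde, a ring B styrene and the intact lower unit as the C6' nucleophile, joined through an ortho-quinone methide on ring A.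
- **Ring order and stereocentres.** Rings A, B, D, E and F are bought, and ring C is the only ring formed, in the penultimate step. C2' and C3' come from (−)-epiafzelechin; C2 and C4 come from the cycloaddition.
- **Protection and endgame.** Every hydroxyl group except the salicyl OH is a benzyl ether and C8' carries bromine, so one hydrogenolysis finishes the synthesis.

Key step: step 6

Assumption: (−)-epiafzelechin is taken as a purchasable isolated natural product; both antipodes of the acid are available, so in step 6 whichever favours the 4S face is used.

**Step 1**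
Reactants: 1 (−)-epiafzelechin
Product: 2 5,7,4'-tri-O-benzyl-(−)-epiafzelechin
Conditions: BnBr (3.3 equiv), K2CO3 (3.5 equiv), DMF, Ar, 0 °C → rt
Reagents that add atoms: benzyl bromide, BrCc1ccccc1
Why: Williamson etherification in which K2CO3 deprotonates only the three phenols and leaves the secondary C3 alcohol alone, while the cold, oxygen-free medium limits C-benzylation of the phloroglucinol ring and base-induced epimerisation at C2, so neither stereocentre is touched.

**Step 2**
Reactants: 2 5,7,4'-tri-O-benzyl-(−)-epiafzelechin
Product: 3 3,5,7,4'-tetra-O-benzyl-(−)-epiafzelechin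
Conditions: NaH (1.5 equiv), BnBr (1.3 equiv), DMF, 0 °C → rt
Reagents that add atoms: benzyl bromide, BrCc1ccccc1
Why: Williamson etherification of the C3 alkoxide masks the last free alcohol, which in step 6 could form a hemiacetal with the aldehyde or add to the methide, and the new ether leaves with the others in step 7.

**Step 3**
Reactants: 3 3,5,7,4'-tetra-O-benzyl-(−)-epiafzelechin
Product: 4 8-bromo-3,5,7,4'-tetra-O-benzyl-(−)-epiafzelechin
Conditions: NBS (1.0 equiv), CH2Cl2, dark, −78 °C → 0 °C
Reagents that add atoms: N-bromosuccinimide, O=C1CCC(=O)N1Br
Why: Electrophilic aromatic bromination in which the trioxygenated benzo ring reacts far faster than the monoalkoxy 2-aryl ring, and one equivalent of NBS at low temperature takes C8 next to O1, as established for 5,7-di-O-benzyl flavan-3-ols, leaving C6 (C6' of the target) as the only free nucleophilic site.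

**Step 4**
Reactants: 5 2,4-dihydroxybenzaldehyde
Product: 6 4-(benzyloxy)-2-hydroxybenzaldehyde
Conditions: BnBr (1.0 equiv), NaHCO3 (1.2 equiv), MeCN, reflux
Reagents that add atoms: benzyl bromide, BrCc1ccccc1
Why: Regioselective Williamson etherification, because the weak base ionises only the more acidic 4-OH (a vinylogous acid) while the 2-OH stays locked in its hydrogen bond to the formyl oxygen.

**Step 5**
Reactants: 7 4-(benzyloxy)benzaldehyde
Product: 8 4-(benzyloxy)styrene
Conditions: Ph3PCH3Br (1.2 equiv), KOtBu (1.2 equiv), THF, 0 °C → rt
Reagents that add atoms: methyltriphenylphosphonium bromide, C[P+](c1ccccc1)(c1ccccc1)c1ccccc1.[Br-]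
Why: Wittig methylenation of a non-enolisable aromatic aldehyde gives the styrene directly and avoids handling polymerisation-prone 4-vinylphenol.

**Step 6**
Reactants: 4 8-bromo-3,5,7,4'-tetra-O-benzyl-(−)-epiafzelechin, 6 4-(benzyloxy)-2-hydroxybenzaldehyde, 8 4-(benzyloxy)styrene
Product: 11 (2S,4S,2'R,3'R)-hexa-O-benzyl-8'-bromo derivative of the target, via benzhydrol 9 (not isolated), via ortho-quinone methide 10 (not isolated)
Conditions: 4 (1.0 equiv), 6 (1.2 equiv), 3,3'-bis(2,4,6-triisopropylphenyl)-1,1'-binaphthalene-2,2'-diyl N-triflylphosphoramide (10 mol %, the enantiomer that delivers the (2S,4S) product), 5 Å MS, PhMe, rt → 40 °C until 4 is consumed; then 0 °C, 8 (3 equiv) added slowly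
Reagents that add atoms: none
Why: Proposed new method: the N-triflylphosphoramide, several pKa units stronger than the parent phosphoric acid, protonates the chelated aldehyde 6 enough for Friedel–Crafts hydroxyalkylation by C6' of 4 (ortho to O5' and O7', para to O1', so still phloroglucinol-like despite the meta bromine), and the doubly donor-stabilised benzhydrol 9 then loses water to the sieves, which pulls the reversible first stage forward and leaves the E ortho-quinone methide 10 hydrogen-bonded and ion-paired to the chiral anion. The closest known reaction types are the acid-promoted condensation of salicylaldehydes with electron-rich arenes through ortho-quinone methides and the chiral phosphoric acid catalysed (4+2) cycloaddition of styrenes with ortho-quinone methides released from isolated ortho-hydroxybenzhydrols; the new element is their merger under one chiral acid in one flask with a flavan-3-ol ether as the arene. Ring C closes by an inverse-electron-demand oxa-Diels–Alder reaction, concerted but strongly asynchronous, in which the CH2 terminus of 8 bonds to the methide carbon (C3–C4) ahead of O1–C2 closure at the 4-benzyloxybenzylic carbon that best carries positive charge, which fixes the regiochemistry. C4 is set by the catalyst, whose 3,3'-aryl groups leave one face of the bound methide open, since C2' and C3' are too remote to bias it; C2 is set relative to C4 by the endo approach of ring B to the E methide, which gives the 2,4-cis diequatorial (2S,4S) flavan, also the more stable epimer should the C2–O1 bond ionise reversibly. Site selectivity at ring D rests on the C8' bromine, only one methide can form because the salicyl OH is the sole free hydroxyl group present, and a second arylation of 10 to a triarylmethane is held back by the two benzyloxy groups that flank C6'. Adding 8 only after 4 has been consumed ensures that any flavan-4-yl cation arising from surplus 6 and 8 finds no ring D to arylate, so that all of 11 is formed through the catalyst-bound methide.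

**Step 7**
Reactants: 11 (2S,4S,2'R,3'R)-hexa-O-benzyl-8'-bromo derivative of the target
Product: 12 CNP0167324.1
Conditions: H2 (1 atm), Pd(OH)2/C, Et3N (1.1 equiv), THF/MeOH, rt; filtration under Ar, Sephadex LH-20
Reagents that add atoms: none
Why: Catalytic hydrogenolysis removes the C8' bromine first, the amine trapping the HBr that would otherwise cleave the acid-labile C4–C6' bond and thereby being tied up as its salt, after which the six benzyl ethers are cleaved while the cyclic C2–O1 and C2'–O1' ethers and all four stereocentres stay intact, as is usual for benzylated flavan-3-ol oligomers.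

**Compound list**
1 | (−)-epiafzelechin, (2R,3R)-2-(4-hydroxyphenyl)chroman-3,5,7-triol | Oc1cc(O)c2C[C@@H](O)[C@@H](c3ccc(O)cc3)Oc2c1 | starting material
2 | 5,7,4'-tri-O-benzyl-(−)-epiafzelechin, (2R,3R)-5,7-bis(benzyloxy)-2-[4-(benzyloxy)phenyl]chroman-3-ol | C(c1ccccc1)Oc1cc(OCc2ccccc2)c2C[C@@H](O)[C@@H](c3ccc(OCc4ccccc4)cc3)Oc2c1 | intermediate
3 | 3,5,7,4'-tetra-O-benzyl-(−)-epiafzelechin, (2R,3R)-3,5,7-tris(benzyloxy)-2-[4-(benzyloxy)phenyl]chroman | C(c1ccccc1)Oc1cc(OCc2ccccc2)c2C[C@@H](OCc3ccccc3)[C@@H](c3ccc(OCc4ccccc4)cc3)Oc2c1 | intermediate
4 | 8-bromo-3,5,7,4'-tetra-O-benzyl-(−)-epiafzelechin, (2R,3R)-3,5,7-tris(benzyloxy)-2-[4-(benzyloxy)phenyl]-8-bromochroman | Brc1c(OCc2ccccc2)cc(OCc2ccccc2)c2C[C@@H](OCc3ccccc3)[C@@H](c3ccc(OCc4ccccc4)cc3)Oc12 | intermediate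
5 | 2,4-dihydroxybenzaldehyde | O=Cc1ccc(O)cc1O | starting material
6 | 4-(benzyloxy)-2-hydroxybenzaldehyde | O=Cc1ccc(OCc2ccccc2)cc1O | intermediate
7 | 4-(benzyloxy)benzaldehyde | O=Cc1ccc(OCc2ccccc2)cc1 | starting material
8 | 4-(benzyloxy)styrene | C=Cc1ccc(OCc2ccccc2)cc1 | intermediate
9 | benzhydrol: [4-(benzyloxy)-2-hydroxyphenyl]carbinol carrying at its carbinol carbon C6 of the chroman 4, both carbinol epimers | OC(c1ccc(OCc2ccccc2)cc1O)c1c(OCc2ccccc2)c(Br)c2c(c1OCc1ccccc1)C[C@@H](OCc1ccccc1)[C@@H](c1ccc(OCc3ccccc3)cc1)O2 | intermediate
10 | (E)-ortho-quinone methide: 3-(benzyloxy)-6-(arylmethylidene)cyclohexa-2,4-dien-1-one, aryl = C6 of the chroman 4, aryl group anti to the carbonyl group | O=C1C=C(OCc2ccccc2)C=C/C1=C\c1c(OCc2ccccc2)c(Br)c2c(c1OCc1ccccc1)C[C@@H](OCc1ccccc1)[C@@H](c1ccc(OCc3ccccc3)cc1)O2 | intermediate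
11 | hexa-O-benzyl-8'-bromo derivative of the target: (2S,4S)-7-(benzyloxy)-2-[4-(benzyloxy)phenyl]chroman-4-yl group on C6' of (2'R,3'R)-3',5',7'-tris(benzyloxy)-2'-[4-(benzyloxy)phenyl]-8'-bromochroman, ring C aryl groups cis | C(c1ccccc1)Oc1ccc([C@@H]2C[C@H](c3c(OCc4ccccc4)c(Br)c4c(c3OCc3ccccc3)C[C@@H](OCc3ccccc3)[C@@H](c3ccc(OCc5ccccc5)cc3)O4)c3ccc(OCc4ccccc4)cc3O2)cc1 | intermediate
12 | CNP0167324.1 | Oc1ccc([C@@H]2C[C@H](c3c(O)cc4c(c3O)C[C@@H](O)[C@@H](c3ccc(O)cc3)O4)c3ccc(O)cc3O2)cc1 | target

**Total step count:** 7. **Longest linear sequence:** 5 (steps 1, 2, 3, 6, 7).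

**Steps most likely to fail**

1. **Step 6.**
   - Risks:
     - Hydroxyalkylation at the crowded, bromine-deactivated C6' may be slow or unfavourable.
     - The two flanking benzyloxy groups may shield both faces of the methide carbon, so that cationic oligomerisation of the styrene outruns the cycloaddition.
     - Hydride transfer from a flanking OCH2Ph group to the methide carbon may intervene.
     - Discrimination between the two methide faces may be weak.
   - Fallback: this route sets out from 4 and comes back at 11. It reverses the polarity of the C4–C6' bond formation and uses only known reactions.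
     - Vilsmeier–Haack formylation of 4 (POCl3, DMF, 0 → 60 °C, then aqueous NaOAc) should give (2R,3R)-3,5,7-tris(benzyloxy)-2-[4-(benzyloxy)phenyl]-8-bromochroman-6-carbaldehyde F1.
     - Commercial 3-(benzyloxy)phenol (Oc1cccc(OCc2ccccc2)c1) is converted with EtMgBr into its bromomagnesium phenolate and treated with F1 in toluene at rt. This chelate-controlled, ortho-selective hydroxyalkylation occurs at the position para to the benzyloxy group and gives benzhydrol 9, now isolated.
     - Benzhydrol 9 and styrene 8 are then submitted to the established two-component (4+2) reaction under the milder 3,3'-bis(2,4,6-triisopropylphenyl)-BINOL phosphoric acid (using the enantiomer that furnishes the drawn configuration; PhMe, 5 Å MS, 0 °C) to give 11.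
     - The C4 epimers are diastereomers, so they can be separated by chromatography if catalyst control is incomplete.

2. **Step 7.**
   - Risks:
     - Debenzylation may stall at the hindered ethers beside the interflavan bond, or at the aliphatic C3' ether, through amine poisoning of the catalyst.
     - The C4–C6' bond may undergo acid-induced fission if HBr escapes the scavenger.
     - The free polyphenol may oxidise in air during work-up.
   - Fallback: this route sets out from 11 and comes back at 12. It separates the two reductive events.
     - Bromine–lithium exchange (n-BuLi, THF, −78 °C) followed by a methanol quench should give the bromine-free hexa-O-benzyl ether of the target F2.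
     - F2 is then hydrogenolysed under strictly neutral conditions (H2, Pd(OH)2/C, THF/MeOH/H2O, rt), with neither HBr nor amine in the flask.

3. **Step 1.**
   - Risks:
     - Ring D may undergo C-benzylation.
     - C2' may epimerise by base-induced opening of ring F through the ring E phenolate.
     - The polyphenolate may oxidise.
   - Fallback: this route sets out from 1 and comes back at 3, so step 2 is bypassed as well.
     - Peracetylation (Ac2O, pyridine, rt) gives (−)-epiafzelechin tetraacetate F3, which is stable and non-phenolic.
     - Treatment with NaH, BnCl and a measured amount of water in DMF (0 °C → rt) cleaves the acetates one at a time and benzylates each oxyanion as it is released, so free phenolate never builds up.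
     - With excess reagents the C3 acetate is exchanged too, and 3 results.

**Further compounds**
F1 | step 6 | (2R,3R)-3,5,7-tris(benzyloxy)-2-[4-(benzyloxy)phenyl]-8-bromochroman-6-carbaldehyde | O=Cc1c(OCc2ccccc2)c(Br)c2c(c1OCc1ccccc1)C[C@@H](OCc1ccccc1)[C@@H](c1ccc(OCc3ccccc3)cc1)O2
F2 | step 7 | bromine-free hexa-O-benzyl ether of the target, (2S,4S,2'R,3'R) | C(c1ccccc1)Oc1ccc([C@@H]2C[C@H](c3c(OCc4ccccc4)cc4c(c3OCc3ccccc3)C[C@@H](OCc3ccccc3)[C@@H](c3ccc(OCc5ccccc5)cc3)O4)c3ccc(OCc4ccccc4)cc3O2)cc1
F3 | step 1 | (−)-epiafzelechin tetraacetate, (2R,3R) | CC(=O)Oc1cc(OC(C)=O)c2C[C@@H](OC(C)=O)[C@@H](c3ccc(OC(C)=O)cc3)Oc2c1
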